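(The earlier runs and the new flask were computed for an exercise; noise was put on by code.)

At 89 min the alpha run held 0.0255 M of Prd, below the 0.0259 M read at 66 min, although 0.0745 M of its Sub had not turned. I therefore read the stall as catalyst deactivation, asked what the end state must be, and reckoned the plateau as early rate times lifetime.

| flask | Sub | Cat | time |
|---|---|---|---|
| alpha | 0.100 M | 0.00300 M |  |
| delta | 0.0400 M | 0.00300 M |  |
| eta | 0.100 M | 0.00150 M |  |
| beta | 0.200 M | 0.00300 M |  |
| zeta | 0.300 M | 0.00300 M | 89 min |

- alpha run (time / min: [Prd] / M): 5.1: 0.0040; 15: 0.0126; 29: 0.0178; 47: 0.0233; 66: 0.0259; 89: 0.0255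
- delta run (time / min: [Prd] / M): 5.1: 0.0043; 15: 0.0076; 29: 0.0113; 47: 0.0176; 66: 0.0177; 89: 0.0220
- eta run (time / min: [Prd] / M): 5.1: 0.0016; 15: 0.0053; 29: 0.0052; 47: 0.0068; 66: 0.0070; 89: 0.0063
- beta run (time / min: [Prd] / M): 5.1: 0.0054; 15: 0.0134; 29: 0.0169; 47: 0.0197; 66: 0.0192; 89: 0.0182

(each reading ± 8 × 10⁻⁴ M)

- Overall: Sub -> Prd, with Cat as catalyst.
- Constant volume, constant temperature.
- Bound and free are read together.
- An order is taken over about fifteen percent of the charge, up and down.

* order of the initial rate in [Sub], near the charge of the alpha run, the rate being that where two percent of its Sub are Prd (one fixed amount of Prd, the same in the runs compared)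
* order of the initial rate in [Cat], near the charge of the alpha run, the rate being that where two percent of its Sub are Prd
* Prd in the zeta run at 89 min, as a share of the Sub charged

The alpha readings from 66 min on average 0.0257 M, and the beta readings from 47 min on average 0.0190 M. My first way took the early rate from the first reading, which gave 0.784 mM min⁻¹ for alpha and 1.06 mM min⁻¹ for beta, though the alpha reading carries a scatter of 20.0 %. The catalyst lifetime, plateau divided by early rate, is then 32.8 min for alpha and 18.0 min for beta. I drew the reciprocal lifetime as a straight line in [Sub], which gave zeta 12.4 min. The same rates gave an order in [Sub] of 0.433, so zeta should start at 1.26 mM min⁻¹ and level at 0.0156 M, or 5.21 % of its Sub. The first readings of alpha and eta gave me an order in [Cat] of 1.32.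

My second way took the lifetime from how far the 15 min reading had climbed towards the plateau on an exponential approach, which gave 22.3 min for alpha and 12.3 min for beta. The two ways part on both runs and by like factors: the lifetime of the first way is longer than that of the second by a factor of 1.47 on alpha and 1.46 on beta. A first reading gives an average rate over the time up to it, and in a slowing flask that average lies below the starting rate, so the first way cheats in this direction on both runs. On alpha the average rate up to 15 min, 0.840 mM min⁻¹, is also higher than the 0.784 mM min⁻¹ up to 5.1 min, which a slowing flask does not allow, so at least one of those two alpha readings strays within its scatter. Yet the second way levels zeta at 0.0156 M, or 5.20 %. A low rate inflates the lifetime, and the product holds, so I trusted the plateau and not either factor. This is a weak check, since both ways share the plateaus. The time 89 min is 7.18 lifetimes of zeta, so its reading should be the plateau.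

The forecast gave 0.5, 1.5 and 5.5 %, arguing that “Death speeds up with Sub”. Its order in [Cat] is higher than mine.

The flask gave 0.51, 1.7 and 5.35 %.

    Cat + Sub ⇌ Cat.Sub, settled at all times (7.150 M⁻¹)
    Cat.Sub + Cat → Prd + 2 Cat (846.0 M⁻¹ min⁻¹)
    Cat.Sub → X + Sub (0.07080 min⁻¹)
    2 Cat ⇌ Cat2, settled at all times (231.0 M⁻¹)

The beta rate stood at 1.2 times the alpha rate. With these rates in place of first readings, the alpha lifetime becomes 27.5 min, the beta lifetime 16.3 min, and the zeta lifetime 11.6 min. The zeta Prd of 0.0161 M then implies a rate of 1.38 mM min⁻¹. The same line gives delta a lifetime of 46.9 min, and with its rate 5.0 × 10⁻⁴ M min⁻¹ it reaches 0.0100 M of Prd at 26.2 min, where the delta run took 24.0 min.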